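**Retrosynthetic overview**
1. Target ⇒ last step: chiral-phosphoric-acid-catalysed dehydrative double ketalisation of the hexaphenolic 2-aryl-1,3-diketone 14, closing the dihydrofuran and chromanone rings together and setting both ketal stereocentres.
2. 14 ⇒ global hydrogenolysis of heptabenzyl diketone 13 ⇒ C-8–C(α) bond by Pinhey arylation of diketone 11 with (R)-tribenzylflavan 7.
3. 7 ⇒ Mitsunobu pyran closure (inversion) of (S)-carbinol 6 ⇐ CBS reduction of ketone 5 ⇐ aryl Grignard 4 + dihydrocoumarin 3 ⇐ 3,5-bis(benzyloxy)phenol 1 + acrylic acid 2.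
4. 11 ⇐ C-acylation of tribenzyl phloroacetophenone 9 with 4-(benzyloxy)benzoyl chloride 10.
5. Ring order: flavan pyran ring first; dihydrofuran and chromanone rings last, in one operation.

Assumption: the target is taken exactly as drawn (flavan C-2 R; ketal carbon S; ring-fusion CH S; cis-fused). The catalyst antipode in step 9 is chosen so that the (S,S)-ketal is formed, and must be confirmed by experiment.

**Step 1**
Reactants: 1 3,5-bis(benzyloxy)phenol; 2 acrylic acid
Product: 3 5,7-bis(benzyloxy)chroman-2-one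
Conditions: Amberlyst-15, ClCH2CH2Cl, 70 °C
Reagents that add atoms: none
Why: Acid-mediated hydroarylation/lactonisation (Friedel–Crafts conjugate addition ortho to the phenol OH, then ring closure) as used for 5,7-dialkoxydihydrocoumarins; the two ortho positions are equivalent, and a non-aromatic solvent at moderate temperature spares the benzyl ethers.

**Step 2**
Reactants: 3 5,7-bis(benzyloxy)chroman-2-one; 4 4-(benzyloxy)phenylmagnesium bromide
Product: 5 1-[4-(benzyloxy)phenyl]-3-[2,4-bis(benzyloxy)-6-hydroxyphenyl]propan-1-one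
Conditions: THF, −78 °C; aq. NH4Cl
Reagents that add atoms: none
Why: Mono-addition of an aryl Grignard reagent to a lactone; the magnesium lactolate formed at −78 °C resists a second addition and opens to the phenolic aryl ketone on work-up.

**Step 3**
Reactants: 5 1-[4-(benzyloxy)phenyl]-3-[2,4-bis(benzyloxy)-6-hydroxyphenyl]propan-1-one
Product: 6 (1S)-1-[4-(benzyloxy)phenyl]-3-[2,4-bis(benzyloxy)-6-hydroxyphenyl]propan-1-ol
Conditions: (R)-Me-CBS (15 mol %), BH3·SMe2 (2.2 equiv), THF, −20 °C; MeOH quench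
Reagents that add atoms: none
Why: Corey–Bakshi–Shibata reduction of an aryl alkyl ketone; the (R)-oxazaborolidine (aryl large, CH2CH2Ar small) gives the (S)-carbinol, the first stereocentre, with one extra equivalent of borane consumed by the phenol.

**Step 4**
Reactants: 6 (1S)-1-[4-(benzyloxy)phenyl]-3-[2,4-bis(benzyloxy)-6-hydroxyphenyl]propan-1-ol
Product: 7 (2R)-5,7-bis(benzyloxy)-2-[4-(benzyloxy)phenyl]chromane
Conditions: PPh3, DIAD, THF, −20 → 0 °C
Reagents that add atoms: none
Why: Intramolecular Mitsunobu etherification; the phenol displaces the activated benzylic oxygen with inversion (S → R) to close the pyran ring, and low temperature limits SN1 leakage of the 4-alkoxybenzylic centre.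

**Step 5**
Reactants: 8 1-(2,4,6-trihydroxyphenyl)ethan-1-one
Product: 9 1-[2,4,6-tris(benzyloxy)phenyl]ethan-1-one
Conditions: BnBr (3.6 equiv), K2CO3, DMF, 80 °C
Reagents that add atoms: benzyl bromide BrCc1ccccc1
Why: Williamson ether synthesis; forcing conditions also benzylate the two hydrogen-bonded ortho hydroxyls.

**Step 6**
Reactants: 9 1-[2,4,6-tris(benzyloxy)phenyl]ethan-1-one; 10 4-(benzyloxy)benzoyl chloride
Product: 11 1-[4-(benzyloxy)phenyl]-3-[2,4,6-tris(benzyloxy)phenyl]propane-1,3-dione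
Conditions: LiHMDS (2.2 equiv), THF, −78 °C, then 10, → 0 °C; aq. HCl
Reagents that add atoms: none
Why: Claisen-type C-acylation of the lithium enolate with an aroyl chloride; two equivalents of base are used because the product diketone is deprotonated as it forms.

**Step 7**
Reactants: 7 (2R)-5,7-bis(benzyloxy)-2-[4-(benzyloxy)phenyl]chromane (1.1 equiv); 11 1-[4-(benzyloxy)phenyl]-3-[2,4,6-tris(benzyloxy)phenyl]propane-1,3-dione
Product: 13 2-{(2R)-5,7-bis(benzyloxy)-2-[4-(benzyloxy)phenyl]chroman-8-yl}-1-[4-(benzyloxy)phenyl]-3-[2,4,6-tris(benzyloxy)phenyl]propane-1,3-dione, via aryllead triacetate 12 (not isolated)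
Conditions: Pb(OAc)4 (1.0 equiv), CHCl3, rt, dark; then 11, pyridine (3 equiv), 40 °C
Reagents that add atoms: none
Why: Electrophilic plumbation at C-8, the most nucleophilic and least hindered position of a 5,7-dibenzyloxyflavan (the site that also brominates), followed by Pinhey arylation (ligand coupling of the aryllead(IV) triacetate with the β-diketone), which tolerates di-ortho-substituted aryl groups; the new methine is stereolabile and left uncontrolled.

**Step 8**
Reactants: 13 heptabenzyl 2-aryl-1,3-diketone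
Product: 14 2-[(2R)-5,7-dihydroxy-2-(4-hydroxyphenyl)chroman-8-yl]-1-(4-hydroxyphenyl)-3-(2,4,6-trihydroxyphenyl)propane-1,3-dione
Conditions: H2 (1 atm), 10 % Pd/C, THF, rt; filter, concentrate cold, use at once
Reagents that add atoms: none
Why: Neutral hydrogenolysis of seven aryl benzyl ethers; the cyclic benzylic ether of the flavan and the aryl ketones survive 1 atm H2 at room temperature, and the flavan stereocentre is untouched.

**Step 9**
Reactants: 14 hexaphenolic 2-aryl-1,3-diketone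
Product: 16 target CNP0179743.1 (cis-fused ketal; ketal carbon S; ring-fusion CH S; flavan C-2 R), via cyclic hemiketal 15 (not isolated)
Conditions: enantiopure TRIP (10 mol %, the antipode that gives 16), 4 Å MS, EtOAc, −20 °C
Reagents that add atoms: none
Why: Proposed new method: a chiral-phosphoric-acid-catalysed dynamic kinetic dehydrative bis-ketalisation, in which the chroman 7-OH first adds reversibly to the 4-hydroxybenzoyl carbonyl to give hemiketal 15, the acid ionises 15 to a phosphate-paired 2-aryl oxocarbenium (para-quinone-methide-like) ion, and the ortho-OH of the trihydroxybenzoyl group, which can only reach the face syn to its own tether, closes the chromanone ring (6-exo) to give the cis-fused ketal; C-3 epimerises through the enolisable open diketone, so the chiral phosphate selects one C-3 epimer and thereby fixes both new centres as S,S, while weak acid, sieves and low temperature keep the kinetic ketal from re-ionising to the aromatic benzofuran or flavone; the closest known reaction types are chiral-phosphoric-acid-catalysed enantioselective spiroketalisation/acetalisation and 1,6-additions to para-quinone methides generated in situ from para-hydroxybenzylic alcohols.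

**Compound list**
1 | 3,5-bis(benzyloxy)phenol | Oc1cc(OCc2ccccc2)cc(OCc2ccccc2)c1 | starting material
2 | acrylic acid | C=CC(=O)O | starting material
3 | 5,7-bis(benzyloxy)chroman-2-one | O=C1CCc2c(OCc3ccccc3)cc(OCc3ccccc3)cc2O1 | intermediate
4 | 4-(benzyloxy)phenylmagnesium bromide | Br[Mg]c1ccc(OCc2ccccc2)cc1 | starting material
5 | 1-[4-(benzyloxy)phenyl]-3-[2,4-bis(benzyloxy)-6-hydroxyphenyl]propan-1-one | O=C(CCc1c(O)cc(OCc2ccccc2)cc1OCc1ccccc1)c1ccc(OCc2ccccc2)cc1 | intermediate
6 | (1S)-1-[4-(benzyloxy)phenyl]-3-[2,4-bis(benzyloxy)-6-hydroxyphenyl]propan-1-ol | O[C@@H](CCc1c(O)cc(OCc2ccccc2)cc1OCc1ccccc1)c1ccc(OCc2ccccc2)cc1 | intermediate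
7 | (2R)-5,7-bis(benzyloxy)-2-[4-(benzyloxy)phenyl]chromane | C1C[C@H](c2ccc(OCc3ccccc3)cc2)Oc2cc(OCc3ccccc3)cc(OCc3ccccc3)c21 | intermediate
8 | 1-(2,4,6-trihydroxyphenyl)ethan-1-one | CC(=O)c1c(O)cc(O)cc1O | starting material
9 | 1-[2,4,6-tris(benzyloxy)phenyl]ethan-1-one | CC(=O)c1c(OCc2ccccc2)cc(OCc2ccccc2)cc1OCc1ccccc1 | intermediate
10 | 4-(benzyloxy)benzoyl chloride | O=C(Cl)c1ccc(OCc2ccccc2)cc1 | starting material
11 | 1-[4-(benzyloxy)phenyl]-3-[2,4,6-tris(benzyloxy)phenyl]propane-1,3-dione | O=C(CC(=O)c1c(OCc2ccccc2)cc(OCc2ccccc2)cc1OCc1ccccc1)c1ccc(OCc2ccccc2)cc1 | intermediate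
12 | {(2R)-5,7-bis(benzyloxy)-2-[4-(benzyloxy)phenyl]chroman-8-yl}lead(IV) triacetate | CC(=O)O[Pb](OC(C)=O)(OC(C)=O)c1c(OCc2ccccc2)cc(OCc2ccccc2)c2CC[C@H](c3ccc(OCc4ccccc4)cc3)Oc12 | intermediate
13 | 2-{(2R)-5,7-bis(benzyloxy)-2-[4-(benzyloxy)phenyl]chroman-8-yl}-1-[4-(benzyloxy)phenyl]-3-[2,4,6-tris(benzyloxy)phenyl]propane-1,3-dione (central CH stereolabile, both epimers and enol) | O=C(c1ccc(OCc2ccccc2)cc1)C(C(=O)c1c(OCc2ccccc2)cc(OCc2ccccc2)cc1OCc1ccccc1)c1c(OCc2ccccc2)cc(OCc2ccccc2)c2CC[C@H](c3ccc(OCc4ccccc4)cc3)Oc12 | intermediate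
14 | 2-[(2R)-5,7-dihydroxy-2-(4-hydroxyphenyl)chroman-8-yl]-1-(4-hydroxyphenyl)-3-(2,4,6-trihydroxyphenyl)propane-1,3-dione (central CH stereolabile) | O=C(c1ccc(O)cc1)C(C(=O)c1c(O)cc(O)cc1O)c1c(O)cc(O)c2CC[C@H](c3ccc(O)cc3)Oc12 | intermediate
15 | cyclic hemiketal of 14: 2-hydroxy-2-(4-hydroxyphenyl)-3-(2,4,6-trihydroxybenzoyl)-2,3-dihydrofuran fused at O-7/C-8 of the (2R)-5-hydroxy-2-(4-hydroxyphenyl)chroman (hemiketal carbons unassigned) | OC1(c2ccc(O)cc2)Oc2cc(O)c3CC[C@H](c4ccc(O)cc4)Oc3c2C1C(=O)c1c(O)cc(O)cc1O | intermediate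
16 | CNP0179743.1: 5,7-dihydroxy-2-(4-hydroxyphenyl)chroman-4-one whose C-2 (S) is bonded to O-7 and whose C-3 (S) is bonded to C-8 of (2R)-5-hydroxy-2-(4-hydroxyphenyl)chroman, forming a cis-fused 2,3-dihydrobenzofuran ketal | O=C1c2c(O)cc(O)cc2O[C@@]2(c3ccc(O)cc3)Oc3cc(O)c4c(c3[C@@H]12)O[C@@H](c1ccc(O)cc1)CC4 | target

**Totals**
Total steps: 9. Longest linear sequence: 7 (steps 1, 2, 3, 4, 7, 8, 9).

**Three steps most likely to fail**

Step 9 (the proposed new ketalisation). The oxocarbenium ion may lose H-3 and aromatise to the 2-aryl-3-aroylbenzofuran or the 3-arylflavone instead of being trapped as the kinetic ketal, and catalyst control over the (S,S)/(R,R) pair may be low. Free 14 may also cyclise without control before the catalyst is added. The fallback uses known reactions and sets out from 13. Chelation-controlled removal of one benzyl ether ortho to the aryl ketone (BCl3, CH2Cl2, −78 °C) gives 2-{(2R)-5,7-bis(benzyloxy)-2-[4-(benzyloxy)phenyl]chroman-8-yl}-1-[2,4-bis(benzyloxy)-6-hydroxyphenyl]-3-[4-(benzyloxy)phenyl]propane-1,3-dione F4. Acid cyclodehydration of F4 (TsOH, toluene, 80 °C, the flavone closure of a Baker–Venkataraman diketone) gives 5,7-bis(benzyloxy)-2-[4-(benzyloxy)phenyl]-3-{(2R)-5,7-bis(benzyloxy)-2-[4-(benzyloxy)phenyl]chroman-8-yl}-4H-chromen-4-one F5. Hydrogenolysis (H2, Pd/C, THF) then gives 5,7-dihydroxy-2-(4-hydroxyphenyl)-3-[(2R)-5,7-dihydroxy-2-(4-hydroxyphenyl)chroman-8-yl]-4H-chromen-4-one F6 as two atropisomeric diastereomers about the hindered C-3–C-8 axis, which are separated by preparative HPLC. A mild base (Et3N, MeCN, 0 °C) induces intramolecular oxa-Michael addition of the chroman 7-OH to flavone C-2 with cis protonation. This transfers the axial configuration to the two new centres, so the matching atropisomer gives 16 and the route comes back at 16; the other atropisomer is recycled by thermal equilibration of the axis.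

Step 7 (plumbation and Pinhey arylation). Pb(IV) may oxidise the substrate or plumbate C-6, and ligand coupling onto a very hindered diaryl diketone may be slow. The fallback sets out from 7. Bromination with NBS (CH2Cl2, −20 °C), which is C-8 selective for 5,7-dibenzyloxyflavans, gives (2R)-5,7-bis(benzyloxy)-2-[4-(benzyloxy)phenyl]-8-bromochromane F2. Palladium-catalysed ketone α-arylation of 9 with F2 (Pd2(dba)3, XPhos, NaOt-Bu, toluene, 80 °C) gives 2-{(2R)-5,7-bis(benzyloxy)-2-[4-(benzyloxy)phenyl]chroman-8-yl}-1-[2,4,6-tris(benzyloxy)phenyl]ethan-1-one F3. C-aroylation of F3 with 10 under soft enolisation (MgBr2·OEt2, i-Pr2NEt, CH2Cl2) comes back to the route at 13; diketone 11 is then not needed.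

Step 4 (Mitsunobu closure). The 4-alkoxybenzylic oxyphosphonium ion may ionise and erode the ee. The fallback sets out from 5. Acid cyclodehydration (TsOH cat., toluene, Dean–Stark) gives 5,7-bis(benzyloxy)-2-[4-(benzyloxy)phenyl]-4H-chromene F1. Iridium-catalysed asymmetric hydrogenation of this enol ether (Ir-phosphinooxazoline BArF catalyst, H2 50 bar, CH2Cl2, antipode chosen for R) comes back to the route at 7 and replaces steps 3 and 4.

**Further compounds**
F1 | step 4 | 5,7-bis(benzyloxy)-2-[4-(benzyloxy)phenyl]-4H-chromene | C1C=C(c2ccc(OCc3ccccc3)cc2)Oc2cc(OCc3ccccc3)cc(OCc3ccccc3)c21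
F2 | step 7 | (2R)-5,7-bis(benzyloxy)-2-[4-(benzyloxy)phenyl]-8-bromochromane | Brc1c(OCc2ccccc2)cc(OCc2ccccc2)c2CC[C@H](c3ccc(OCc4ccccc4)cc3)Oc12
F3 | step 7 | 2-{(2R)-5,7-bis(benzyloxy)-2-[4-(benzyloxy)phenyl]chroman-8-yl}-1-[2,4,6-tris(benzyloxy)phenyl]ethan-1-one | O=C(Cc1c(OCc2ccccc2)cc(OCc2ccccc2)c2CC[C@H](c3ccc(OCc4ccccc4)cc3)Oc12)c1c(OCc2ccccc2)cc(OCc2ccccc2)cc1OCc1ccccc1
F4 | step 9 | 2-{(2R)-5,7-bis(benzyloxy)-2-[4-(benzyloxy)phenyl]chroman-8-yl}-1-[2,4-bis(benzyloxy)-6-hydroxyphenyl]-3-[4-(benzyloxy)phenyl]propane-1,3-dione | O=C(c1ccc(OCc2ccccc2)cc1)C(C(=O)c1c(O)cc(OCc2ccccc2)cc1OCc1ccccc1)c1c(OCc2ccccc2)cc(OCc2ccccc2)c2CC[C@H](c3ccc(OCc4ccccc4)cc3)Oc12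
F5 | step 9 | 5,7-bis(benzyloxy)-2-[4-(benzyloxy)phenyl]-3-{(2R)-5,7-bis(benzyloxy)-2-[4-(benzyloxy)phenyl]chroman-8-yl}-4H-chromen-4-one | O=c1c(-c2c(OCc3ccccc3)cc(OCc3ccccc3)c3CC[C@H](c4ccc(OCc5ccccc5)cc4)Oc23)c(-c2ccc(OCc3ccccc3)cc2)oc2cc(OCc3ccccc3)cc(OCc3ccccc3)c12
F6 | step 9 | 5,7-dihydroxy-2-(4-hydroxyphenyl)-3-[(2R)-5,7-dihydroxy-2-(4-hydroxyphenyl)chroman-8-yl]-4H-chromen-4-one | O=c1c(-c2c(O)cc(O)c3CC[C@H](c4ccc(O)cc4)Oc23)c(-c2ccc(O)cc2)oc2cc(O)cc(O)c12
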